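**Plan**

- Retrosynthesis: after removal of the last silyl group, the C40 chain is cut at C11=C12 and C11'=C12'. This works because C12–C12' is a symmetrical C10 triene ending in two equivalent formyl carbons, flanked by two different C15 units (ring A with C7–C11, ring B with C7'–C11') whose allylic C11 and C11' can each carry phosphorus.
- The ring B salt is cut at C6'–C7' (ring enol triflate + C5 enynol), the ring A salt at C6–C7 (ring enone + C5 acetylide).
- Forward: both six-membered rings are those of 4-oxoisophorone and no ring is formed. Each ring is extended by the same C5 enynol to a C15 tributylphosphonium salt, and the chain is joined in one flask, ring B + C10 first (C11'=C12'), then ring A (C11=C12).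
- Stereocentres: C3' and C3 come from catalyst-controlled transfer hydrogenation of 4-oxoisophorone with the two enantiomeric catalysts. C6 comes from substrate-controlled acetylide addition syn to the silyloxy group, and C3 is then inverted (Mitsunobu) to give the cis-3,6-diol.
- Double bonds: 9E and 9'E come from the enynol, 7E from hydroalumination, 11E and 11'E from E-selective tributylphosphonium ylides.

Key step: step 16

Remark (numbering): C1–C15 (ring A half) and C1'–C15' (ring B half) are carotenoid locants; the systematic names of the C9 and C15 compounds carry their own ring numbering.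

Remark (assumption): the sense of induction in steps 1 and 7 is assigned by the usual CH/π model of transfer hydrogenation, with the enone π-system in the place of an aryl group; if it were found reversed, the two ligand enantiomers would simply change places (TsDPEN = N-tosyl-1,2-diphenylethane-1,2-diamine).

**Ring B fragment**

Step 1
Reactants: 1 4-oxoisophorone
Product: 2 (4S)-4-hydroxy-2,6,6-trimethylcyclohex-2-en-1-one
Conditions: RuCl[(S,S)-TsDPEN](p-cymene) (1 mol%), i-PrONa (2 mol%), i-PrOH, rt
Reagents that add atoms: none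
Why: Noyori-type asymmetric transfer hydrogenation should reduce only the unhindered C4 carbonyl (the C1 carbonyl lies between a quaternary carbon and a methyl-bearing sp2 carbon), and the (S,S) ligand sets the new C4 stereocentre as S.

Step 2
Reactants: 2 (4S)-4-hydroxy-2,6,6-trimethylcyclohex-2-en-1-one
Product: 3 (4S)-4-(tert-butyldimethylsilyloxy)-2,6,6-trimethylcyclohex-2-en-1-one
Conditions: TBSCl, imidazole, DMF, rt
Reagents that add atoms: tert-butyldimethylsilyl chloride, CC(C)(C)[Si](C)(C)Cl
Why: Imidazole-promoted silylation of a secondary allylic alcohol leaves the stereocentre untouched.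

Step 3
Reactants: 3 (4S)-4-(tert-butyldimethylsilyloxy)-2,6,6-trimethylcyclohex-2-en-1-one
Product: 5 (4R)-4-(tert-butyldimethylsilyloxy)-2,6,6-trimethylcyclohex-1-en-1-yl trifluoromethanesulfonate, via lithium enolate 4 (not isolated)
Conditions: LiBH(s-Bu)3, THF, −78 °C; then PhNTf2, −78 °C → rt
Reagents that add atoms: N-phenylbis(trifluoromethanesulfonimide), O=S(=O)(N(c1ccccc1)S(=O)(=O)C(F)(F)F)C(F)(F)F
Why: Conjugate reduction of the β-unsubstituted, carbonyl-hindered enone by the bulky borohydride gives the C1–C2 enolate regiospecifically, and O-sulfonylation traps it (reductive enol triflate formation); the stereocentre is not involved and only its descriptor changes from S to R.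

Step 4
Reactants: 5 ring B enol triflate; 6 (E)-3-methylpent-2-en-4-yn-1-ol
Product: 7 (2E)-5-[(4R)-4-(tert-butyldimethylsilyloxy)-2,6,6-trimethylcyclohex-1-en-1-yl]-3-methylpent-2-en-4-yn-1-ol
Conditions: Pd(PPh3)4 (5 mol%), CuI (10 mol%), i-Pr2NH, DMF, rt → 45 °C
Reagents that add atoms: none
Why: Sonogashira coupling of a vinyl triflate with a terminal alkyne (zerovalent palladium with CuI) forms C6'–C7', carries in the 9'E geometry of the enynol and tolerates the free primary hydroxyl.

Step 5
Reactants: 7 ring B C15 alcohol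
Product: 8 (4R)-1-[(3E)-5-bromo-3-methylpent-3-en-1-yn-1-yl]-4-(tert-butyldimethylsilyloxy)-2,6,6-trimethylcyclohex-1-ene
Conditions: CBr4, PPh3, CH2Cl2, 0 °C
Reagents that add atoms: carbon tetrabromide, BrC(Br)(Br)Br
Why: Appel bromination converts the primary allylic alcohol into the bromide under neutral conditions that spare the silyl ether and the E enyne.

Step 6
Reactants: 8 ring B C15 bromide
Product: 9 tributyl{(2E)-5-[(4R)-4-(tert-butyldimethylsilyloxy)-2,6,6-trimethylcyclohex-1-en-1-yl]-3-methylpent-2-en-4-yn-1-yl}phosphonium bromide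
Conditions: PBu3, CH2Cl2, 0 °C → rt
Reagents that add atoms: tributylphosphine, CCCCP(CCCC)CCCC
Why: SN2 quaternisation of the allylic bromide by the nucleophilic trialkylphosphine gives the salt; tributyl is chosen over triphenyl because its allylic ylides olefinate with high E selectivity.

**Ring A fragment**

Step 7
Reactants: 1 4-oxoisophorone
Product: 10 (4R)-4-hydroxy-2,6,6-trimethylcyclohex-2-en-1-one
Conditions: RuCl[(R,R)-TsDPEN](p-cymene) (1 mol%), i-PrONa (2 mol%), i-PrOH, rt
Reagents that add atoms: none
Why: The same asymmetric transfer hydrogenation with the enantiomeric ligand sets C4 as R, which is the C3 epimer needed because this centre is inverted in step 12.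

Step 8
Reactants: 10 (4R)-4-hydroxy-2,6,6-trimethylcyclohex-2-en-1-one
Product: 11 (4R)-2,6,6-trimethyl-4-(trimethylsilyloxy)cyclohex-2-en-1-one
Conditions: TMSCl, imidazole, CH2Cl2, 0 °C
Reagents that add atoms: chlorotrimethylsilane, C[Si](C)(C)Cl
Why: Silylation gives an ether that survives the organolithium addition yet can later be removed by mild methanolysis beside a tert-butyldimethylsilyl ether.

Step 9
Reactants: 6 (E)-3-methylpent-2-en-4-yn-1-ol
Product: 12 tert-butyl(dimethyl){[(2E)-3-methylpent-2-en-4-yn-1-yl]oxy}silane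
Conditions: TBSCl, imidazole, DMF, rt
Reagents that add atoms: tert-butyldimethylsilyl chloride, CC(C)(C)[Si](C)(C)Cl
Why: Routine silylation of the primary alcohol leaves the alkyne C–H as the only acidic site.

Step 10
Reactants: 12 silylated enynol; 11 ring A enone trimethylsilyl ether
Product: 15 (1R,4R)-1-[(3E)-5-(tert-butyldimethylsilyloxy)-3-methylpent-3-en-1-yn-1-yl]-2,6,6-trimethylcyclohex-2-ene-1,4-diol, via lithium acetylide 13 (not isolated), via silylated adduct 14 (not isolated)
Conditions: n-BuLi, THF, −78 °C; then 11, −78 °C; then MeOH, K2CO3 (cat.), rt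
Reagents that add atoms: none
Why: 1,2-Addition of a lithium acetylide to the enone, in whose half-chair the silyloxy group is pseudo-equatorial and one methyl of the gem-dimethyl carbon is axial on the opposite face, should occur anti to that methyl and therefore syn to the silyloxy group, setting C6 as R with the two oxygens trans; base-catalysed methanolysis then removes only the trimethylsilyl group.

Step 11
Reactants: 15 trans-enyne diol
Product: 16 (1R,4R)-1-[(1E,3E)-5-(tert-butyldimethylsilyloxy)-3-methylpenta-1,3-dien-1-yl]-2,6,6-trimethylcyclohex-2-ene-1,4-diol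
Conditions: NaAlH2(OCH2CH2OMe)2, THF, 0 °C → rt; aq. potassium sodium tartrate
Reagents that add atoms: none
Why: Hydroxyl-directed trans-hydroalumination of the propargylic alcohol followed by protonolysis gives the 7E alkene (E-selective propargylic alcohol reduction) without touching the stereocentres.

Step 12
Reactants: 16 trans-diene diol
Product: 17 (1S,4R)-4-[(1E,3E)-5-(tert-butyldimethylsilyloxy)-3-methylpenta-1,3-dien-1-yl]-4-hydroxy-3,5,5-trimethylcyclohex-2-en-1-yl benzoate
Conditions: PhCO2H, PPh3, DIAD (added last, slowly), toluene, 0 °C → rt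
Reagents that add atoms: benzoic acid, O=C(O)c1ccccc1
Why: Mitsunobu esterification activates only the secondary allylic hydroxyl (the tertiary one is inert) and benzoate displaces it by SN2 with inversion, turning C3 from R to S and so creating the cis relation of the C3 and C6 oxygens.

Step 13
Reactants: 17 ring A benzoate silyl ether
Product: 18 (1S,4R)-4-hydroxy-4-[(1E,3E)-5-hydroxy-3-methylpenta-1,3-dien-1-yl]-3,5,5-trimethylcyclohex-2-en-1-yl benzoate
Conditions: Bu4NF, AcOH, THF, 0 °C → rt
Reagents that add atoms: none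
Why: Buffered fluoride desilylation frees the primary alcohol while the benzoate and the acid-sensitive tertiary diallylic alcohol are left alone.

Step 14
Reactants: 18 ring A C15 alcohol
Product: 19 (1S,4R)-4-[(1E,3E)-5-bromo-3-methylpenta-1,3-dien-1-yl]-4-hydroxy-3,5,5-trimethylcyclohex-2-en-1-yl benzoate
Conditions: CBr4, PPh3, CH2Cl2, −20 °C
Reagents that add atoms: carbon tetrabromide, BrC(Br)(Br)Br
Why: Appel bromination at low temperature is selective for the primary allylic hydroxyl, since the tertiary alcohol does not react with the phosphonium reagent, and the neutral medium avoids ionisation at C6.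

Step 15
Reactants: 19 ring A C15 bromide
Product: 20 tributyl{(2E,4E)-5-[(1R,4S)-4-(benzoyloxy)-1-hydroxy-2,6,6-trimethylcyclohex-2-en-1-yl]-3-methylpenta-2,4-dien-1-yl}phosphonium bromide
Conditions: PBu3, CH2Cl2, 0 °C → rt
Reagents that add atoms: tributylphosphine, CCCCP(CCCC)CCCC
Why: SN2 quaternisation of the labile allylic bromide, used at once, gives the ring A salt with the free tertiary hydroxyl and the benzoate intact.

**Assembly**

Step 16
Reactants: 9 ring B C15 phosphonium bromide; 21 (2E,4E,6E)-2,7-dimethylocta-2,4,6-trienedial; 20 ring A C15 phosphonium bromide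
Product: 26 3'-O-(tert-butyldimethylsilyl) ether of the target (all-E), via ring B ylide 22 (not isolated), via C25 apo-aldehyde 23 (not isolated), via ring A ylide 24 (not isolated), via C40 benzoate 25 (not isolated)
Conditions: NaOMe (1.1 equiv, 1 M in MeOH) added slowly to 9 and 21 (1.2 equiv), CH2Cl2, −20 → 0 °C; then 20 (1.4 equiv), NaOMe (1.6 equiv), 0 °C → rt; then MeOH, NaOMe (2 equiv), rt; Ar, dark
Reagents that add atoms: none
Why: Methoxide deprotonates each tributylphosphonium salt at its allylic CH2 to a conjugated ylide (22, then 24), which adds to a formyl carbon of the trienedial and collapses through an oxaphosphetane to the alkene and Bu3P=O; this is the classical Wittig C15 + C10 + C15 carotenoid assembly run as two condensations in one flask. No ring is closed and no stereocentre is formed: the only new bonds are C11'=C12' and C11=C12. Site selectivity is secured in the first stage by making 9 the limiting partner and generating its ylide slowly in the presence of excess 21, so that the ylide meets dialdehyde rather than the vinylogously extended, less electrophilic mono-adduct 23, which is then consumed by an excess of 20. E geometry at both new double bonds should follow from the trialkylphosphonium (rather than triarylphosphonium) ylides, which spares the product an iodine or thermal equilibration that could drag the 9'E enyne bond towards its Z form. The tertiary C6 hydroxyl, the silyl ether and the alkyne are inert to ylides and methoxide, while the benzoate, which methoxide would attack in any case, is methanolysed on purpose at the end (Zemplén transesterification) so that all ring A material converges on 26. The silylated ring B end and the free diol at ring A give the cross product a polarity between those of the two symmetrical bis-adducts, which should make its chromatographic isolation simple.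

Step 17
Reactants: 26 3'-O-silyl ether of the target
Product: 27 (3S,6R,3'R)-7',8'-didehydro-ε,β-carotene-3,6,3'-triol (all-E; ring A locants unprimed), the target
Conditions: Bu4NF, THF, 0 °C → rt, dark
Reagents that add atoms: none
Why: Fluoride desilylation of the secondary silyl ether under non-acidic conditions, which the polyene, the alkyne and the tertiary diallylic alcohol tolerate, frees the C3' hydroxyl and completes the target.

**Compound list**

1 | 4-oxoisophorone (2,6,6-trimethylcyclohex-2-ene-1,4-dione) | CC1=CC(=O)CC(C)(C)C1=O | starting material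
2 | (4S)-4-hydroxy-2,6,6-trimethylcyclohex-2-en-1-one | CC1=C[C@@H](O)CC(C)(C)C1=O | intermediate
3 | (4S)-4-(tert-butyldimethylsilyloxy)-2,6,6-trimethylcyclohex-2-en-1-one | CC1=C[C@@H](O[Si](C)(C)C(C)(C)C)CC(C)(C)C1=O | intermediate
4 | lithium (4R)-4-(tert-butyldimethylsilyloxy)-2,6,6-trimethylcyclohex-1-en-1-olate | [Li+].[O-]C1=C(C)C[C@@H](O[Si](C)(C)C(C)(C)C)CC1(C)C | intermediate (not isolated)
5 | (4R)-4-(tert-butyldimethylsilyloxy)-2,6,6-trimethylcyclohex-1-en-1-yl trifluoromethanesulfonate | FC(F)(F)S(=O)(=O)OC1=C(C)C[C@@H](O[Si](C)(C)C(C)(C)C)CC1(C)C | intermediate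
6 | (E)-3-methylpent-2-en-4-yn-1-ol | OC/C=C(\C)C#C | starting material
7 | (2E)-5-[(4R)-4-(tert-butyldimethylsilyloxy)-2,6,6-trimethylcyclohex-1-en-1-yl]-3-methylpent-2-en-4-yn-1-ol | OC/C=C(\C)C#CC1=C(C)C[C@@H](O[Si](C)(C)C(C)(C)C)CC1(C)C | intermediate
8 | (4R)-1-[(3E)-5-bromo-3-methylpent-3-en-1-yn-1-yl]-4-(tert-butyldimethylsilyloxy)-2,6,6-trimethylcyclohex-1-ene | BrC/C=C(\C)C#CC1=C(C)C[C@@H](O[Si](C)(C)C(C)(C)C)CC1(C)C | intermediate
9 | tributyl{(2E)-5-[(4R)-4-(tert-butyldimethylsilyloxy)-2,6,6-trimethylcyclohex-1-en-1-yl]-3-methylpent-2-en-4-yn-1-yl}phosphonium bromide (ring B salt) | CCCC[P+](CCCC)(CCCC)C/C=C(\C)C#CC1=C(C)C[C@@H](O[Si](C)(C)C(C)(C)C)CC1(C)C.[Br-] | intermediate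
10 | (4R)-4-hydroxy-2,6,6-trimethylcyclohex-2-en-1-one | CC1=C[C@H](O)CC(C)(C)C1=O | intermediate
11 | (4R)-2,6,6-trimethyl-4-(trimethylsilyloxy)cyclohex-2-en-1-one | CC1=C[C@H](O[Si](C)(C)C)CC(C)(C)C1=O | intermediate
12 | tert-butyl(dimethyl){[(2E)-3-methylpent-2-en-4-yn-1-yl]oxy}silane | C#C/C(C)=C/CO[Si](C)(C)C(C)(C)C | intermediate
13 | lithium (3E)-5-(tert-butyldimethylsilyloxy)-3-methylpent-3-en-1-yn-1-ide | [Li+].[C-]#C/C(C)=C/CO[Si](C)(C)C(C)(C)C | intermediate (not isolated)
14 | (1R,4R)-1-[(3E)-5-(tert-butyldimethylsilyloxy)-3-methylpent-3-en-1-yn-1-yl]-2,6,6-trimethyl-4-(trimethylsilyloxy)cyclohex-2-en-1-ol (lithium alkoxide in the flask until methanol is added) | CC1=C[C@H](O[Si](C)(C)C)CC(C)(C)[C@]1(O)C#C/C(C)=C/CO[Si](C)(C)C(C)(C)C | intermediate (not isolated)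
15 | (1R,4R)-1-[(3E)-5-(tert-butyldimethylsilyloxy)-3-methylpent-3-en-1-yn-1-yl]-2,6,6-trimethylcyclohex-2-ene-1,4-diol (1,4-trans diol) | CC1=C[C@H](O)CC(C)(C)[C@]1(O)C#C/C(C)=C/CO[Si](C)(C)C(C)(C)C | intermediate
16 | (1R,4R)-1-[(1E,3E)-5-(tert-butyldimethylsilyloxy)-3-methylpenta-1,3-dien-1-yl]-2,6,6-trimethylcyclohex-2-ene-1,4-diol (1,4-trans diol) | CC1=C[C@H](O)CC(C)(C)[C@]1(O)/C=C/C(C)=C/CO[Si](C)(C)C(C)(C)C | intermediate
17 | (1S,4R)-4-[(1E,3E)-5-(tert-butyldimethylsilyloxy)-3-methylpenta-1,3-dien-1-yl]-4-hydroxy-3,5,5-trimethylcyclohex-2-en-1-yl benzoate (oxygens cis) | CC1=C[C@@H](OC(=O)c2ccccc2)CC(C)(C)[C@]1(O)/C=C/C(C)=C/CO[Si](C)(C)C(C)(C)C | intermediate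
18 | (1S,4R)-4-hydroxy-4-[(1E,3E)-5-hydroxy-3-methylpenta-1,3-dien-1-yl]-3,5,5-trimethylcyclohex-2-en-1-yl benzoate | CC1=C[C@@H](OC(=O)c2ccccc2)CC(C)(C)[C@]1(O)/C=C/C(C)=C/CO | intermediate
19 | (1S,4R)-4-[(1E,3E)-5-bromo-3-methylpenta-1,3-dien-1-yl]-4-hydroxy-3,5,5-trimethylcyclohex-2-en-1-yl benzoate | CC1=C[C@@H](OC(=O)c2ccccc2)CC(C)(C)[C@]1(O)/C=C/C(C)=C/CBr | intermediate
20 | tributyl{(2E,4E)-5-[(1R,4S)-4-(benzoyloxy)-1-hydroxy-2,6,6-trimethylcyclohex-2-en-1-yl]-3-methylpenta-2,4-dien-1-yl}phosphonium bromide (ring A salt) | CC1=C[C@@H](OC(=O)c2ccccc2)CC(C)(C)[C@]1(O)/C=C/C(C)=C/C[P+](CCCC)(CCCC)CCCC.[Br-] | intermediate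
21 | (2E,4E,6E)-2,7-dimethylocta-2,4,6-trienedial | O=C/C(C)=C/C=C/C=C(\C)C=O | starting material
22 | ring B ylide: tributylphosphonium ylide of 9 (carbanion at C11') | CCCC[P+](CCCC)(CCCC)[CH-]/C=C(\C)C#CC1=C(C)C[C@@H](O[Si](C)(C)C(C)(C)C)CC1(C)C | intermediate (not isolated)
23 | C25 apo-aldehyde: (2E,4E,6E,8E,10E)-13-[(4R)-4-(tert-butyldimethylsilyloxy)-2,6,6-trimethylcyclohex-1-en-1-yl]-2,7,11-trimethyltrideca-2,4,6,8,10-pentaen-12-ynal | O=C/C(C)=C/C=C/C=C(C)/C=C/C=C(\C)C#CC1=C(C)C[C@@H](O[Si](C)(C)C(C)(C)C)CC1(C)C | intermediate (not isolated)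
24 | ring A ylide: tributylphosphonium ylide of 20 (carbanion at C11) | CC1=C[C@@H](OC(=O)c2ccccc2)CC(C)(C)[C@]1(O)/C=C/C(C)=C/[CH-][P+](CCCC)(CCCC)CCCC | intermediate (not isolated)
25 | C40 benzoate: 3-O-benzoyl-3'-O-(tert-butyldimethylsilyl) derivative of the target (all-E) | CC1=C[C@@H](OC(=O)c2ccccc2)CC(C)(C)[C@]1(O)/C=C/C(C)=C/C=C/C(C)=C/C=C/C=C(C)/C=C/C=C(\C)C#CC1=C(C)C[C@@H](O[Si](C)(C)C(C)(C)C)CC1(C)C | intermediate (not isolated)
26 | (3S,6R,3'R)-3'-(tert-butyldimethylsilyloxy)-7',8'-didehydro-ε,β-carotene-3,6-diol (all-E) | CC1=C[C@@H](O)CC(C)(C)[C@]1(O)/C=C/C(C)=C/C=C/C(C)=C/C=C/C=C(C)/C=C/C=C(\C)C#CC1=C(C)C[C@@H](O[Si](C)(C)C(C)(C)C)CC1(C)C | intermediate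
27 | (3S,6R,3'R)-7',8'-didehydro-ε,β-carotene-3,6,3'-triol (all-E) | CC1=C[C@@H](O)CC(C)(C)[C@]1(O)/C=C/C(C)=C/C=C/C(C)=C/C=C/C=C(C)/C=C/C=C(\C)C#CC1=C(C)C[C@@H](O)CC1(C)C | target

**Step count and risks**

Total step count: 17. Longest linear sequence: 10 steps (steps 7, 8, 10, 11, 12, 13, 14, 15, 16, 17, from 4-oxoisophorone).

Step 16. What may go wrong is loss of site control: the first ylide may condense twice with the dialdehyde before the second salt is added, and dialdehyde left over would take up two ring A units; some Z alkene may also form at the new double bonds. The fallback enforces site control with a protecting group instead of by stoichiometry. It sets out from 21 and 9. Dialdehyde 21 would be treated with one equivalent of HC(OMe)3 and a trace of TsOH in MeOH to give its mono(dimethyl acetal), (2E,4E,6E)-8,8-dimethoxy-2,7-dimethylocta-2,4,6-trienal F1, separated from diacetal and unchanged 21. F1 can react only once with the ylide from 9 (NaOMe, CH2Cl2) and would give the C25 dimethyl acetal F2. Brief exposure to pyridinium tosylate in wet acetone would then free the aldehyde, and the fallback returns to the route at 23, now isolated and purified. Compound 23 would be condensed with 20 and methanolysed as in the later stages of step 16 to give 26.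

Step 10. What may go wrong is poor or reversed facial selectivity in the carbonyl addition, the acetylide entering anti instead of syn to the silyloxy group. If the anti mode prevails, the other enantiomeric series leads to the same cis-diol without any inversion. The fallback sets out from 2, already made in step 1. Silylation (TMSCl, imidazole) would give (4S)-2,6,6-trimethyl-4-(trimethylsilyloxy)cyclohex-2-en-1-one F3. Addition of acetylide 13 and methanolysis as in step 10 would pass through the silylated adduct F4 and give the cis-configured enyne diol F5. Reduction as in step 11 would give the cis-configured diene diol F6. Plain benzoylation of its secondary hydroxyl (BzCl, pyridine, 0 °C; the tertiary hydroxyl does not acylate) returns to the route at 17, and the Mitsunobu step is dropped.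

Step 12. What may go wrong is ionisation of the activated allylic alcohol (partial retention or allylic transposition), elimination to a cyclohexadiene, internal displacement by the tertiary hydroxyl, which sits on the rear face, or cycloaddition of the azodicarboxylate to the side-chain diene.

Further compounds
F1 | step 16 | (2E,4E,6E)-8,8-dimethoxy-2,7-dimethylocta-2,4,6-trienal | O=C/C(C)=C/C=C/C=C(\C)C(OC)OC
F2 | step 16 | dimethyl acetal of C25 apo-aldehyde 23 | COC(OC)/C(C)=C/C=C/C=C(C)/C=C/C=C(\C)C#CC1=C(C)C[C@@H](O[Si](C)(C)C(C)(C)C)CC1(C)C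
F3 | step 10 | (4S)-2,6,6-trimethyl-4-(trimethylsilyloxy)cyclohex-2-en-1-one | CC1=C[C@@H](O[Si](C)(C)C)CC(C)(C)C1=O
F4 | step 10 | (1R,4S)-1-[(3E)-5-(tert-butyldimethylsilyloxy)-3-methylpent-3-en-1-yn-1-yl]-2,6,6-trimethyl-4-(trimethylsilyloxy)cyclohex-2-en-1-ol | CC1=C[C@@H](O[Si](C)(C)C)CC(C)(C)[C@]1(O)C#C/C(C)=C/CO[Si](C)(C)C(C)(C)C
F5 | step 10 | (1R,4S)-1-[(3E)-5-(tert-butyldimethylsilyloxy)-3-methylpent-3-en-1-yn-1-yl]-2,6,6-trimethylcyclohex-2-ene-1,4-diol | CC1=C[C@@H](O)CC(C)(C)[C@]1(O)C#C/C(C)=C/CO[Si](C)(C)C(C)(C)C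
F6 | step 10 | (1R,4S)-1-[(1E,3E)-5-(tert-butyldimethylsilyloxy)-3-methylpenta-1,3-dien-1-yl]-2,6,6-trimethylcyclohex-2-ene-1,4-diol | CC1=C[C@@H](O)CC(C)(C)[C@]1(O)/C=C/C(C)=C/CO[Si](C)(C)C(C)(C)C
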